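**Retrosynthetic overview**

1. Locants: O1, C2, C3, C3a, C4–C7, C7a and ring A (the benzene ring) belong to the dihydrobenzofuran with the Z-styryl group on C4. Primed locants and ring B belong to the dihydrobenzofuran bonded to C3 through C5'.
2. Feature used: ring A has oxygen on C6 and C7a, hydrogen on C5 and C7, and its two carbon substituents on the neighbouring C3a and C4. A 1,3-dioxygenated butadiene leaves exactly this pattern on an alkynyl ketone whose carbonyl carbon is C3.
3. Disconnections: the Z-alkene goes back to a diarylalkyne. C2–C3 comes from carbene insertion into the OCH2Ar group of a C7a benzyl ether, the carbene carbon being the former ketone C3. C4–C5 and C3a–C7a come from Diels–Alder reaction and aromatisation of a penta-2,4-diyn-1-one. The C3–alkyne bond comes from acetylide addition to the C5' aldehyde.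
4. Ring order: first the furan ring on ring B (C–H insertion with Rh2(R-PTAD)4, acid equilibration to trans), then benzene ring A (cycloaddition), then the furan ring on ring A (insertion with Rh2(S-PTAD)4, acid equilibration).
5. End game: the seven methyl ethers are cleaved while the arm is still an alkyne, and the acid-sensitive Z-alkene is made in the last step.

Key step: step 12

Assumption: Rh2(R-PTAD)4 is taken to give the (3R) and Rh2(S-PTAD)4 the (3S) cis-dihydrobenzofuran. If the sense of induction is the reverse, the two commercial catalyst enantiomers are exchanged.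

Abbreviation: ArB = (2R,3R)-3-(3,5-dimethoxyphenyl)-7-methoxy-2-(4-methoxyphenyl)-2,3-dihydrobenzofuran-5-yl.

**Route**

Step 1
Reactants: 1 5-bromo-2-hydroxy-3-methoxybenzaldehyde; 2 4-methoxybenzyl chloride
Product: 3 5-bromo-3-methoxy-2-[(4-methoxybenzyl)oxy]benzaldehyde
Conditions: K2CO3, NaI (cat.), DMF, 60 °C
Reagents that add atoms: none
Why: Williamson ether synthesis of an acidic ortho-formylphenol with a reactive benzylic chloride; the new OCH2Ar carbon is the future C2'.

Step 2
Reactants: 3 5-bromo-3-methoxy-2-[(4-methoxybenzyl)oxy]benzaldehyde; 4 1-bromo-3,5-dimethoxybenzene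
Product: 6 {5-bromo-3-methoxy-2-[(4-methoxybenzyl)oxy]phenyl}(3,5-dimethoxyphenyl)methanol (racemic), via Grignard reagent 5 (not isolated)
Conditions: 4, Mg, THF, reflux; then 3, 0 °C; then H2O
Reagents that add atoms: none
Why: Grignard addition to the aldehyde is much faster at 0 °C than any exchange at the aryl bromide of 3; the carbinol centre forms racemic and is erased in step 3.

Step 3
Reactants: 6 the diarylmethanol
Product: 7 {5-bromo-3-methoxy-2-[(4-methoxybenzyl)oxy]phenyl}(3,5-dimethoxyphenyl)methanone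
Conditions: MnO2 (activated, excess), CH2Cl2, reflux
Reagents that add atoms: none
Why: MnO2 oxidation of a doubly benzylic alcohol leaves the benzyl ether and the aryl bromide untouched.

Step 4
Reactants: 7 the diaryl ketone
Product: 8 hydrazone of 7 (C=N isomers)
Conditions: N2H4·H2O (excess), AcOH (cat.), EtOH, reflux, Ar
Reagents that add atoms: hydrazine, NN
Why: Acid-catalysed condensation of hydrazine with a benzophenone that has only one ortho substituent is the standard entry to diaryldiazomethanes.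

Step 5
Reactants: 8 hydrazone of 7
Product: 10 (2S,3R)-5-bromo-3-(3,5-dimethoxyphenyl)-7-methoxy-2-(4-methoxyphenyl)-2,3-dihydrobenzofuran (cis), via diazo compound 9 (not isolated)
Conditions: MnO2, CH2Cl2, rt, filter; then Rh2(R-PTAD)4 (1 mol %), CH2Cl2, 0 °C
Reagents that add atoms: none
Why: MnO2 dehydrogenates the hydrazone to the donor/donor diazo compound 9, whose dirhodium carbene inserts into the ether-activated benzylic C–H bond (intramolecular 1,5 C–H insertion, established for hydrazones of 2-benzyloxybenzophenones); the chiral carboxylate ligands fix C3' as R and the compact transition state puts the two aryl groups cis, so C2' is S.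

Step 6
Reactants: 10 the cis bromide
Product: 11 (2R,3R)-5-bromo-3-(3,5-dimethoxyphenyl)-7-methoxy-2-(4-methoxyphenyl)-2,3-dihydrobenzofuran (trans)
Conditions: TFA (5 equiv), CH2Cl2 (dilute), 0 °C to rt
Reagents that add atoms: none
Why: Acid-catalysed epimerisation by reversible heterolysis of the O1'–C2' bond gives a 4-methoxybenzyl cation that recloses on the phenol to the less strained trans isomer, so C2' goes from S to R under control of the untouched C3'.

Step 7
Reactants: 11 the trans bromide
Product: 13 ArB-carbaldehyde, via aryllithium 12 (not isolated)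
Conditions: n-BuLi, THF, −78 °C; DMF, −78 to 0 °C; then H2O
Reagents that add atoms: N,N-dimethylformamide, CN(C)C=O
Why: Bromine–lithium exchange at −78 °C outruns any deprotonation and DMF formylates the aryllithium; C2' and C3' are not acidic enough to be touched.

Step 8
Reactants: 14 4-ethynylanisole; 15 1,1-dichloroethene
Product: 16 1-(3-chlorobut-3-en-1-yn-1-yl)-4-methoxybenzene
Conditions: 15 (5 equiv), Pd(PPh3)4 (5 mol %), CuI (5 mol %), n-BuNH2, toluene, rt, Ar
Reagents that add atoms: none
Why: Sonogashira-type alkynylation of 1,1-dichloroethene stops after one C–Cl bond because the dichloride is in excess and the remaining chloride is less reactive; exclusion of air suppresses oxidative alkyne dimerisation.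

Step 9
Reactants: 16 the chloroenyne; 13 ArB-carbaldehyde
Product: 18 1-ArB-5-(4-methoxyphenyl)penta-2,4-diyn-1-ol (both carbinol epimers), via lithium diynide 17 (not isolated)
Conditions: 16, LDA (2 equiv per 16), THF, −78 °C; then 13, −78 to 0 °C; then H2O
Reagents that add atoms: none
Why: LDA dehydrochlorinates the 2-chloroenyne and deprotonates the resulting diyne, so the sensitive terminal butadiyne is never handled, and the diynide adds 1,2 to the non-enolisable aldehyde; the carbinol centre is erased in step 10.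

Step 10
Reactants: 18 the diynol
Product: 19 1-ArB-5-(4-methoxyphenyl)penta-2,4-diyn-1-one
Conditions: MnO2 (activated), CH2Cl2, rt
Reagents that add atoms: none
Why: MnO2 oxidation of an alcohol that is both benzylic and propargylic is fast and neutral, and leaves the diyne and the dihydrofuran intact.

Step 11
Reactants: 20 methyl (E)-3-methoxybut-2-enoate
Product: 22 (1E)-1,3-dimethoxy-1-(trimethylsilyloxy)buta-1,3-diene, via lithium dienolate 21 (not isolated)
Conditions: LDA, THF, −78 °C; TMSCl, −78 °C to rt; distillation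
Reagents that add atoms: chlorotrimethylsilane, C[Si](C)(C)Cl
Why: γ-Deprotonation of the vinylogous carbonate gives the extended dienolate, which the hard silyl chloride traps on oxygen (silyl ketene acetal formation).

Step 12
Reactants: 19 the diynone; 22 the ketene-acetal diene
Product: 24 ArB 2-hydroxy-4-methoxy-6-[(4-methoxyphenyl)ethynyl]phenyl ketone, via cyclohexadiene cycloadduct 23 (not isolated)
Conditions: 22 (3 equiv), toluene, 80 °C, Ar; then 1 M HCl, THF, rt
Reagents that add atoms: none
Why: This is a normal-electron-demand, strongly asynchronous Diels–Alder reaction in which the unsubstituted CH2 terminus of 22, its most nucleophilic carbon, bonds to the ynone β-carbon (C4–C5) and the acetal carbon then bonds to the α-carbon (C3a–C7a) to give the cyclohexa-1,4-diene 23. Dilute acid removes the silyl group, the hemiketal expels methanol and the dienone tautomerises, so ring A appears as the C7a phenol with the C6 methyl ether in place. The closest known reaction type is the cycloaddition–aromatisation of 1-alkoxy-1-silyloxy-3-alkoxybutadienes with acetylenic ketones and esters to ortho-acyl resorcinol monoethers. Ring A closes in the [4+2] mode with four carbons from 22 and two from 19; no lasting stereocentre is made, since the mixed-acetal carbon of 23 is lost on aromatisation, and C2' and C3' are not touched. Regioselectivity rests on the matched polarisation of diene and ynone; chemoselectivity for the proximal triple bond rests on its direct conjugation with the carbonyl group, while the distal one is deactivated and shielded by the 4-methoxyphenyl donor. The hydrogen bond between the new hydroxyl and the ketone sets this oxygen apart from every methyl ether for step 13.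

Step 13
Reactants: 24 the hydroxy ketone; 2 4-methoxybenzyl chloride
Product: 25 ArB 4-methoxy-2-[(4-methoxybenzyl)oxy]-6-[(4-methoxyphenyl)ethynyl]phenyl ketone
Conditions: K2CO3, n-Bu4NI (cat.), DMF, 70 °C
Reagents that add atoms: none
Why: Williamson ether synthesis at the only free hydroxyl, whose chelate is broken by carbonate in DMF; the new OCH2Ar carbon is the future C2.

Step 14
Reactants: 25 the benzyloxy ketone
Product: 26 hydrazone of 25 (C=N isomers)
Conditions: N2H4·H2O (30 equiv), AcOH (cat.), n-BuOH, 100 °C, Ar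
Reagents that add atoms: hydrazine, NN
Why: Acid-catalysed hydrazone formation should still proceed because the two ortho groups (an ether oxygen and a linear alkyne) are slim, the unactivated diarylalkyne is not attacked by nitrogen without a π-acid, and exclusion of air prevents diimide reduction.

Step 15
Reactants: 26 hydrazone of 25
Product: 28 (2R,3S)-3-ArB-6-methoxy-2-(4-methoxyphenyl)-4-[(4-methoxyphenyl)ethynyl]-2,3-dihydrobenzofuran (cis on ring A), via diazo compound 27 (not isolated)
Conditions: MnO2, CH2Cl2, rt, filter; then Rh2(S-PTAD)4 (2 mol %), CH2Cl2, 0 °C to rt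
Reagents that add atoms: none
Why: The same hydrazone oxidation and 1,5 C–H insertion as in step 5, now with the enantiomeric catalyst, fixes C3 as S and gives the cis isomer (C2 R); the doubly activated OCH2Ar hydrogen reaches the carbene carbon through a six-membered transition state whereas attack on the linear ortho alkyne needs a strained 5-endo closure, and donor/donor carbenes prefer C–H insertion to addition to π bonds.

Step 16
Reactants: 28 the cis heptamethyl ether
Product: 29 (2S,3S)-3-ArB-6-methoxy-2-(4-methoxyphenyl)-4-[(4-methoxyphenyl)ethynyl]-2,3-dihydrobenzofuran (trans on both furan rings)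
Conditions: TFA (5 equiv), CH2Cl2 (dilute), 0 °C, short contact
Reagents that add atoms: none
Why: Acid-catalysed epimerisation as in step 6 inverts only C2 (R to S) under control of C3; the freed C7a phenol stays next to the cation, so reclosure should outrun attack by the alkyne, and ring B can only return to trans.

Step 17
Reactants: 29 the all-trans heptamethyl ether
Product: 30 (2S,3S)-3-[(2R,3R)-3-(3,5-dihydroxyphenyl)-7-hydroxy-2-(4-hydroxyphenyl)-2,3-dihydrobenzofuran-5-yl]-2-(4-hydroxyphenyl)-4-[(4-hydroxyphenyl)ethynyl]-2,3-dihydrobenzofuran-6-ol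
Conditions: BBr3 (20 equiv), CH2Cl2, −78 °C to rt; then H2O, 0 °C
Reagents that add atoms: none
Why: Lewis-acid ether cleavage with BBr3 is known both for methoxylated diarylalkynes and for 2,3-diaryldihydrobenzofuran methyl ethers; the excess reagent ties up every ether oxygen and so weakens the donors that would stabilise a C2 or a vinyl cation, there is no methoxy group ortho to the alkyne that could cyclise onto it, and any reversible C2–O opening returns to the trans rings while C3 and C3' stay fixed.

Step 18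
Reactants: 30 the heptaphenol alkyne
Product: 31 target CNP0172909.2, 4-[(Z)-2-(4-hydroxyphenyl)ethenyl] analogue of 30
Conditions: H2 (1 atm), 5% Pd/CaCO3 poisoned with Pb(OAc)2, quinoline, EtOAc–MeOH, rt, stopped after one equivalent of H2
Reagents that add atoms: none
Why: Partial hydrogenation delivers both hydrogens to one face of the internal alkyne on the poisoned palladium surface and so sets the Z geometry; lead and quinoline hold back over-reduction, Z to E isomerisation and hydrogenolysis of the benzylic C–O bonds, and as the last step it keeps the Z-stilbene away from acid.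

**Compound list**

1 | 5-bromo-2-hydroxy-3-methoxybenzaldehyde | O=Cc1cc(Br)cc(OC)c1O | starting material
2 | 4-methoxybenzyl chloride | COc1ccc(CCl)cc1 | starting material
3 | 5-bromo-3-methoxy-2-[(4-methoxybenzyl)oxy]benzaldehyde | O=Cc1cc(Br)cc(OC)c1OCc1ccc(OC)cc1 | intermediate
4 | 1-bromo-3,5-dimethoxybenzene | COc1cc(Br)cc(OC)c1 | starting material
5 | 3,5-dimethoxyphenylmagnesium bromide | COc1cc(OC)cc([Mg]Br)c1 | intermediate
6 | {5-bromo-3-methoxy-2-[(4-methoxybenzyl)oxy]phenyl}(3,5-dimethoxyphenyl)methanol, racemic | OC(c1cc(OC)cc(OC)c1)c1cc(Br)cc(OC)c1OCc1ccc(OC)cc1 | intermediate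
7 | {5-bromo-3-methoxy-2-[(4-methoxybenzyl)oxy]phenyl}(3,5-dimethoxyphenyl)methanone | O=C(c1cc(OC)cc(OC)c1)c1cc(Br)cc(OC)c1OCc1ccc(OC)cc1 | intermediate
8 | hydrazone of 7 | NN=C(c1cc(OC)cc(OC)c1)c1cc(Br)cc(OC)c1OCc1ccc(OC)cc1 | intermediate
9 | diazo compound from 8 | [N-]=[N+]=C(c1cc(OC)cc(OC)c1)c1cc(Br)cc(OC)c1OCc1ccc(OC)cc1 | intermediate
10 | (2S,3R)-5-bromo-3-(3,5-dimethoxyphenyl)-7-methoxy-2-(4-methoxyphenyl)-2,3-dihydrobenzofuran (cis) | Brc1cc(OC)c2c(c1)[C@@H](c1cc(OC)cc(OC)c1)[C@@H](c1ccc(OC)cc1)O2 | intermediate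
11 | (2R,3R)-5-bromo-3-(3,5-dimethoxyphenyl)-7-methoxy-2-(4-methoxyphenyl)-2,3-dihydrobenzofuran (trans) | Brc1cc(OC)c2c(c1)[C@@H](c1cc(OC)cc(OC)c1)[C@H](c1ccc(OC)cc1)O2 | intermediate
12 | ArB-lithium | [Li]c1cc(OC)c2c(c1)[C@@H](c1cc(OC)cc(OC)c1)[C@H](c1ccc(OC)cc1)O2 | intermediate
13 | ArB-carbaldehyde | O=Cc1cc(OC)c2c(c1)[C@@H](c1cc(OC)cc(OC)c1)[C@H](c1ccc(OC)cc1)O2 | intermediate
14 | 4-ethynylanisole | C#Cc1ccc(OC)cc1 | starting material
15 | 1,1-dichloroethene | C=C(Cl)Cl | starting material
16 | 1-(3-chlorobut-3-en-1-yn-1-yl)-4-methoxybenzene | C=C(Cl)C#Cc1ccc(OC)cc1 | intermediate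
17 | lithium 4-(4-methoxyphenyl)buta-1,3-diynide | [Li]C#CC#Cc1ccc(OC)cc1 | intermediate
18 | 1-ArB-5-(4-methoxyphenyl)penta-2,4-diyn-1-ol, both carbinol epimers | COc1ccc(C#CC#CC(O)c2cc(OC)c3c(c2)[C@@H](c2cc(OC)cc(OC)c2)[C@H](c2ccc(OC)cc2)O3)cc1 | intermediate
19 | 1-ArB-5-(4-methoxyphenyl)penta-2,4-diyn-1-one | COc1ccc(C#CC#CC(=O)c2cc(OC)c3c(c2)[C@@H](c2cc(OC)cc(OC)c2)[C@H](c2ccc(OC)cc2)O3)cc1 | intermediate
20 | methyl (E)-3-methoxybut-2-enoate | CO/C(C)=C/C(=O)OC | starting material
21 | lithium dienolate of 20 | C=C(OC)/C=C(\OC)O[Li] | intermediate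
22 | (1E)-1,3-dimethoxy-1-(trimethylsilyloxy)buta-1,3-diene | C=C(OC)/C=C(\OC)O[Si](C)(C)C | intermediate
23 | cyclohexa-1,4-diene cycloadduct (acetal carbon unassigned) | COC1=CC(OC)(O[Si](C)(C)C)C(C(=O)c2cc(OC)c3c(c2)[C@@H](c2cc(OC)cc(OC)c2)[C@H](c2ccc(OC)cc2)O3)=C(C#Cc2ccc(OC)cc2)C1 | intermediate
24 | ArB 2-hydroxy-4-methoxy-6-[(4-methoxyphenyl)ethynyl]phenyl ketone | COc1ccc(C#Cc2cc(OC)cc(O)c2C(=O)c2cc(OC)c3c(c2)[C@@H](c2cc(OC)cc(OC)c2)[C@H](c2ccc(OC)cc2)O3)cc1 | intermediate
25 | ArB 4-methoxy-2-[(4-methoxybenzyl)oxy]-6-[(4-methoxyphenyl)ethynyl]phenyl ketone | COc1ccc(C#Cc2cc(OC)cc(OCc3ccc(OC)cc3)c2C(=O)c2cc(OC)c3c(c2)[C@@H](c2cc(OC)cc(OC)c2)[C@H](c2ccc(OC)cc2)O3)cc1 | intermediate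
26 | hydrazone of 25 | COc1ccc(C#Cc2cc(OC)cc(OCc3ccc(OC)cc3)c2C(=NN)c2cc(OC)c3c(c2)[C@@H](c2cc(OC)cc(OC)c2)[C@H](c2ccc(OC)cc2)O3)cc1 | intermediate
27 | diazo compound from 26 | COc1ccc(C#Cc2cc(OC)cc(OCc3ccc(OC)cc3)c2C(=[N+]=[N-])c2cc(OC)c3c(c2)[C@@H](c2cc(OC)cc(OC)c2)[C@H](c2ccc(OC)cc2)O3)cc1 | intermediate
28 | (2R,3S)-3-ArB-6-methoxy-2-(4-methoxyphenyl)-4-[(4-methoxyphenyl)ethynyl]-2,3-dihydrobenzofuran (cis on ring A) | COc1ccc(C#Cc2cc(OC)cc3c2[C@H](c2cc(OC)c4c(c2)[C@@H](c2cc(OC)cc(OC)c2)[C@H](c2ccc(OC)cc2)O4)[C@H](c2ccc(OC)cc2)O3)cc1 | intermediate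
29 | (2S,3S)-3-ArB-6-methoxy-2-(4-methoxyphenyl)-4-[(4-methoxyphenyl)ethynyl]-2,3-dihydrobenzofuran (all trans) | COc1ccc(C#Cc2cc(OC)cc3c2[C@H](c2cc(OC)c4c(c2)[C@@H](c2cc(OC)cc(OC)c2)[C@H](c2ccc(OC)cc2)O4)[C@@H](c2ccc(OC)cc2)O3)cc1 | intermediate
30 | heptaphenol alkyne (2S,3S,2'R,3'R) | Oc1ccc(C#Cc2cc(O)cc3c2[C@H](c2cc(O)c4c(c2)[C@@H](c2cc(O)cc(O)c2)[C@H](c2ccc(O)cc2)O4)[C@@H](c2ccc(O)cc2)O3)cc1 | intermediate
31 | CNP0172909.2 (2S,3S,2'R,3'R, Z) | Oc1ccc(/C=C\c2cc(O)cc3c2[C@H](c2cc(O)c4c(c2)[C@@H](c2cc(O)cc(O)c2)[C@H](c2ccc(O)cc2)O4)[C@@H](c2ccc(O)cc2)O3)cc1 | target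

**Step count**

Total: 18 steps. Longest linear sequence: 16 steps (1–7, 9, 10, 12–18).

**Steps most likely to fail**

Step 12.
- What may go wrong: the diene may attack the far, aryl-bearing end of the diynone or add across the distal triple bond. It may be lost by silyl transfer or hydrolysis before it cycloadds. Aromatisation may run by loss of silanol instead of methanol.
- Fallback: ring A is taken from a ready-made arene instead of being built. It sets out from 4, 14 and 11 and comes back at 24.
- Vilsmeier–Haack formylation of 4 (POCl3, DMF) should give 2-bromo-4,6-dimethoxybenzaldehyde F1. Sonogashira coupling of F1 with 14 (PdCl2(PPh3)2, CuI, Et3N, 60 °C) should give 2,4-dimethoxy-6-[(4-methoxyphenyl)ethynyl]benzaldehyde F2.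
- Addition of aryllithium 12, made from 11 as in step 7, should give the diarylmethanol F3, and MnO2 should oxidise it to the dimethoxy ketone F4.
- BCl3 (CH2Cl2, −78 to 0 °C) is guided by chelation to the carbonyl oxygen and should cleave only the C7a methyl ether to give 24. The same treatment would also convert any C7a methyl ether that step 12 forms by loss of silanol.

Step 15.
- What may go wrong: the carbene may be diverted by the neighbouring triple bond. Facial selectivity may be eroded by the two ortho substituents or by a mismatched pairing with the ring B stereocentres. Step 14, which feeds it, may be slow, or hydrazone nitrogen may cyclise onto the alkyne.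
- Fallback: C2 is brought in as a sulfur-ylide carbon in a formal [4+1] annulation with an ortho-quinone methide. It sets out from 24 and 2 and comes back at 29.
- NaBH4 (THF–MeOH) should reduce 24 to the ortho-hydroxybenzhydrol F5, and p-toluenesulfinic acid (CH2Cl2, rt) should convert this into the benzhydryl sulfone F6. Dimethyl sulfide and 2 should give (4-methoxybenzyl)dimethylsulfonium chloride F7.
- Cs2CO3 (CH2Cl2, rt) should release the ortho-quinone methide F8 from F6 and the ylide from F7. Conjugate addition and displacement of dimethyl sulfide by the phenoxide should close the furan ring trans, with no acid step.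
- Only the remote ring B can bias the face, so 29 and the (2R,3R) ring A diastereomer F9 are both to be expected. They are diastereomers and are separated by chromatography.

Step 17.
- What may go wrong: the C2–O1 bond may ionise under the Lewis acid, and the cation may then be captured by the triple bond on C4 (5-exo closure) or lose the C3 proton. HBr may add to the electron-rich alkyne on work-up. Cleavage of seven ethers may remain incomplete.
- Fallback: the protecting groups are exchanged before the furan ring on ring A exists, so that the last deprotection is neutral. It sets out from 24 and comes back at 30.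
- BBr3 is used on 24, where the ketone and its ortho phenol are locked in a boron chelate and no C2–O1 bond is present. This should give the heptaphenol ketone F10.
- Allyl bromide (6 equiv), K2CO3, acetone should cap the six unchelated phenols and leave the C7a hydroxyl free, giving the hexaallyl ether F11.
- SOCl2 and commercial 4-(allyloxy)benzyl alcohol (C=CCOc1ccc(CO)cc1) should give 4-(allyloxy)benzyl chloride F12, which alkylates F11 (K2CO3, DMF) to the heptaallyl ketone F13.
- The sequence of steps 14–16 should then lead through the hydrazone F14 and the diazo compound F15 to the cis dihydrobenzofuran F16 and, with TFA, to the trans heptaallyl ether F17.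
- Tsuji–Trost deallylation with zerovalent palladium (Pd(PPh3)4, K2CO3, MeOH, rt) should give 30 without any strong acid.

**Further compounds**

F1 | step 12 | 2-bromo-4,6-dimethoxybenzaldehyde | O=Cc1c(Br)cc(OC)cc1OC
F2 | step 12 | 2,4-dimethoxy-6-[(4-methoxyphenyl)ethynyl]benzaldehyde | O=Cc1c(OC)cc(OC)cc1C#Cc1ccc(OC)cc1
F3 | step 12 | ArB{2,4-dimethoxy-6-[(4-methoxyphenyl)ethynyl]phenyl}methanol, both carbinol epimers | COc1ccc(C#Cc2cc(OC)cc(OC)c2C(O)c2cc(OC)c3c(c2)[C@@H](c2cc(OC)cc(OC)c2)[C@H](c2ccc(OC)cc2)O3)cc1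
F4 | step 12 | ArB 2,4-dimethoxy-6-[(4-methoxyphenyl)ethynyl]phenyl ketone | COc1ccc(C#Cc2cc(OC)cc(OC)c2C(=O)c2cc(OC)c3c(c2)[C@@H](c2cc(OC)cc(OC)c2)[C@H](c2ccc(OC)cc2)O3)cc1
F5 | step 15 | ArB{2-hydroxy-4-methoxy-6-[(4-methoxyphenyl)ethynyl]phenyl}methanol, both carbinol epimers | COc1ccc(C#Cc2cc(OC)cc(O)c2C(O)c2cc(OC)c3c(c2)[C@@H](c2cc(OC)cc(OC)c2)[C@H](c2ccc(OC)cc2)O3)cc1
F6 | step 15 | 2-[ArB(tosyl)methyl]-5-methoxy-3-[(4-methoxyphenyl)ethynyl]phenol | COc1ccc(C#Cc2cc(OC)cc(O)c2C(c2cc(OC)c3c(c2)[C@@H](c2cc(OC)cc(OC)c2)[C@H](c2ccc(OC)cc2)O3)S(=O)(=O)c2ccc(C)cc2)cc1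
F7 | step 15 | (4-methoxybenzyl)dimethylsulfonium chloride | COc1ccc(C[S+](C)C)cc1.[Cl-]
F8 | step 15 | ortho-quinone methide from F6 | O=C1C=C(OC)C=C(C#Cc2ccc(OC)cc2)C1=Cc1cc(OC)c2c(c1)[C@@H](c1cc(OC)cc(OC)c1)[C@H](c1ccc(OC)cc1)O2
F9 | step 15 | (2R,3R) ring A diastereomer of 29 | COc1ccc(C#Cc2cc(OC)cc3c2[C@@H](c2cc(OC)c4c(c2)[C@@H](c2cc(OC)cc(OC)c2)[C@H](c2ccc(OC)cc2)O4)[C@H](c2ccc(OC)cc2)O3)cc1
F10 | step 17 | heptaphenol ketone from 24 | Oc1ccc(C#Cc2cc(O)cc(O)c2C(=O)c2cc(O)c3c(c2)[C@@H](c2cc(O)cc(O)c2)[C@H](c2ccc(O)cc2)O3)cc1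
F11 | step 17 | hexaallyl ether of F10, C7a hydroxyl free | C=CCOc1ccc(C#Cc2cc(OCC=C)cc(O)c2C(=O)c2cc(OCC=C)c3c(c2)[C@@H](c2cc(OCC=C)cc(OCC=C)c2)[C@H](c2ccc(OCC=C)cc2)O3)cc1
F12 | step 17 | 4-(allyloxy)benzyl chloride | C=CCOc1ccc(CCl)cc1
F13 | step 17 | C7a 4-(allyloxy)benzyl ether of F11 | C=CCOc1ccc(C#Cc2cc(OCC=C)cc(OCc3ccc(OCC=C)cc3)c2C(=O)c2cc(OCC=C)c3c(c2)[C@@H](c2cc(OCC=C)cc(OCC=C)c2)[C@H](c2ccc(OCC=C)cc2)O3)cc1
F14 | step 17 | hydrazone of F13 | C=CCOc1ccc(C#Cc2cc(OCC=C)cc(OCc3ccc(OCC=C)cc3)c2C(=NN)c2cc(OCC=C)c3c(c2)[C@@H](c2cc(OCC=C)cc(OCC=C)c2)[C@H](c2ccc(OCC=C)cc2)O3)cc1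
F15 | step 17 | diazo compound from F14 | C=CCOc1ccc(C#Cc2cc(OCC=C)cc(OCc3ccc(OCC=C)cc3)c2C(=[N+]=[N-])c2cc(OCC=C)c3c(c2)[C@@H](c2cc(OCC=C)cc(OCC=C)c2)[C@H](c2ccc(OCC=C)cc2)O3)cc1
F16 | step 17 | heptaallyl analogue of 28 (2R,3S, cis on ring A) | C=CCOc1ccc(C#Cc2cc(OCC=C)cc3c2[C@H](c2cc(OCC=C)c4c(c2)[C@@H](c2cc(OCC=C)cc(OCC=C)c2)[C@H](c2ccc(OCC=C)cc2)O4)[C@H](c2ccc(OCC=C)cc2)O3)cc1
F17 | step 17 | heptaallyl analogue of 29 (2S,3S, all trans) | C=CCOc1ccc(C#Cc2cc(OCC=C)cc3c2[C@H](c2cc(OCC=C)c4c(c2)[C@@H](c2cc(OCC=C)cc(OCC=C)c2)[C@H](c2ccc(OCC=C)cc2)O4)[C@@H](c2ccc(OCC=C)cc2)O3)cc1
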